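Counting comes first: on the proposed steps each target made frees one by-product, and each side product holds two starting-material units and has used up one target. So the by-product made so far is S/2 + P, with S the side product and P the target in percent of the starting material charged. Base binds by-product as salt, which gives the base ceiling 60.0 %: the S that the charged base can take up with P near nil, 2 times the base charge over the starting-material charge.

| flask | starting material | coupling partner | base | remark | time |
|---|---|---|---|---|---|
| autumn | 13 mM | 26 mM | 3.9 mM | run made earlier |  |
| spring | 13 mM | 58 mM | 3.9 mM | run made earlier |  |
| teal | 13 mM | 39.0 mM | 3.90 mM |  | 25 min |
| red | 13 mM | 39.0 mM | 3.90 mM |  | 220 min |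
| ochre | 13 mM | 39.0 mM | 3.90 mM |  | 75 min |

- autumn (time / min: starting material / %, target / %, side product / %): 1.50: 92.8, 0.6, 0.8; 3.00: 86.4, 1.0, 0.6; 6.00: 75.2, 0, 3.4; 10.0: 63.9, 1.4, 4.4; 20.0: 46.2, 0.9, 9.6
- spring (time / min: starting material / %, target / %, side product / %): 4.00: 80.7, 2.2, 2.8; 8.00: 64.1, 2.5, 7.8; 12.0: 52.0, 2.4, 11.9; 15.0: 46.8, 2.7, 13.7; 20.0: 38.3, 2.4, 18.5

(readings scatter by 0.5 percentage points)

1. which of these there is most of at the end, counted by the starting material in it, teal (starting material / side product / target)
2. which of these there is most of at the end, counted by the starting material in it, red (starting material / side product / target)
3. which of these there is most of at the end, counted by the starting material in it, ochre (starting material / side product / target)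
4. how much there is at the end of the one of these that leads, in percent of the starting material charged: teal
5. how much there is at the end of the one of these that leads, in percent of the starting material charged: red
6. how much there is at the end of the one of these that leads, in percent of the starting material charged: ochre

How close does red come to that ceiling? Call the pool whatever is neither S nor P, that is starting material plus dormant form, and let κ be its pseudo-first-order decay constant. Read at the last reading and scaled to the 39.0 mM of coupling partner, κ is 0.00832 min⁻¹ from autumn and 0.00788 min⁻¹ from spring, so I take the pace as first order in partner.

From above, I hold the larger κ for the 220 min of red, which gives S plus P of 84.0 %. I count that high while base holds if the pace goes with starting material, which is 48.4 % of the pool at spring's last reading, but it counts no burst past the ceiling. From below, I take on my own judgement 0.5 of the smaller κ, which gives S plus P of 58.0 %, just under the ceiling. So my estimated bracket for red runs from 58.0 % to 84.0 %, and I expect red near the ceiling or past it.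

The forecast gives teal starting material at 38 %, red side product at 70 % and ochre side product at 36 %. Its red figure lies inside my bracket, and of red it says “the remaining pool cannot overtake it”.

The flasks give teal starting material at 37.1 %, red side product at 68.0 % and ochre side product at 33.3 %.

    starting material + coupling partner + by-product → target + 2 by-product (k = 11.0 M⁻² s⁻¹)
    starting material ⇌ dormant form (K = 1.60, k = 7.50 × 10⁻⁴ s⁻¹)
    starting material + target → side product (k = 0.500 M⁻¹ s⁻¹)
    base + by-product ⇌ salt, settled at all times (K = 3.00 × 10⁵ M⁻¹)
    starting material + coupling partner → target + by-product (k = 0.00280 M⁻¹ s⁻¹)

In ochre at 75.0 min, the direct step uses coupling partner 49 times as fast as the by-product-assisted step. Ochre stands under the ceiling with 39 % of its base left, and its by-product count of 18.2 % matches the 18.2 % of base used, both in percent of the starting material charged. Red stands over the ceiling, with 0.29 % of its base left and 1.16 mM of by-product free. Ochre's leader changes with less partner: the neighbour at 23 mM holds starting material at 28.1 %, ahead of side product at 21.9 %.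

The readings come from a simulation with made-up constants; scatter was added.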